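**Retrosynthetic overview**

- Formosanatin D ⇐ its 5-O-methyl ether (chelation-directed demethylation last). Pyranone ring C, and with it the furan ring F, ⇐ intramolecular SNAr of a β-keto lactone enolate oxygen on the last C–F of ring A. The β-keto lactone ⇐ C-acylation of a ring B/D benzofuranone by a ring A/E acid chloride.
- Ring A/E acid ⇐ fluorine-directed lithiation and carboxylation of 5-fluoro-7-methoxy-2,2-dimethylchromane ⇐ formal [3+3] annulation of 2,6-difluoro-4-methoxybenzyl bromide with 2,2-dimethyloxirane. The benzylic Grignard reagent opens the epoxide (CH2–CH2 bond of ring E), then the tertiary alkoxide displaces an ortho fluoride (ring E O–C-7 bond).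
- Enabling feature: C-8 of ring A, which carries the benzylic CH2 of ring E, is flanked by the two oxygen-bearing carbons C-7 and C-8a. In the precursor both are C–F and homotopic, so the CH2–C(CH3)2–O unit of the epoxide can be bridged from the benzylic carbon to either one without a regiochemical choice. The fluorine left at C-8a later serves as leaving group for O-1 of ring C.
- Ring B/D lactone ⇐ Mukaiyama–Michael addition of a ketene silyl acetal to 2,2-dimethyl-2H-chromene-5,8-dione, then lactonisation ⇐ oxidative demethylation ⇐ phenylboronic acid-mediated chromenylation of 2,5-dimethoxyphenol with 3-methylbut-2-enal.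
- Order of ring formation: D (step 1), the lactone ring that becomes furan ring F (step 3), E (step 4), C (step 8). Rings A and B come from the two starting arenes.

Key step: step 4

Remark: isoflavonoid numbering is used for the target (ring A: C-4a, C-5 to C-8, C-8a; ring C: O-1, C-2, C-3, C-4; ring B: C-1′ to C-6′; ring D = 2H-pyran on ring B, ring E = dihydropyran on ring A, ring F = furan). The target has no stereocentre, so no configuration has to be set.

**Route**

Step 1
Reactants: 1 2,5-dimethoxyphenol; 2 3-methylbut-2-enal
Product: 3 5,8-dimethoxy-2,2-dimethyl-2H-chromene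
Conditions: PhB(OH)2 (1.0 equiv.), AcOH, toluene, reflux (Dean–Stark)
Reagents that add atoms: none
Why: Phenylboronic acid templates an ortho-specific phenol–enal condensation (chromenylation) at C-6, the only free ortho position of 1, and the resulting 1,3,2-benzodioxaborin should collapse on heating to an ortho-quinone methide that closes by oxa-6π electrocyclisation to the 2H-chromene, water being the only by-product.

Step 2
Reactants: 3 5,8-dimethoxy-2,2-dimethyl-2H-chromene
Product: 4 2,2-dimethyl-2H-chromene-5,8-dione
Conditions: (NH4)2Ce(NO3)6 (2.2 equiv.), MeCN–H2O, 0 °C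
Reagents that add atoms: water, O
Why: Oxidative demethylation of the para-dimethoxyarene by tetravalent cerium (arene radical cation, ipso attack of water, loss of methanol) should be much faster than oxidation of the styrenic double bond and gives the para-quinone.

Step 3
Reactants: 4 2,2-dimethyl-2H-chromene-5,8-dione; 5 tert-butyl[(1-methoxyethenyl)oxy]dimethylsilane
Product: 7 lactone of 2-[8-(tert-butyldimethylsilyloxy)-5-hydroxy-2,2-dimethyl-2H-chromen-6-yl]acetic acid (O-5 acylated; a pyrano-fused benzofuran-2(3H)-one), via hydroxy ester 6 (not isolated)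
Conditions: tBuMe2SiOTf (5 mol%), CH2Cl2, −78 → −20 °C; then camphorsulfonic acid (10 mol%), toluene, 80 °C
Reagents that add atoms: none
Why: In this Mukaiyama–Michael addition the ketene silyl acetal should attack C-6 (chromene numbering), β to the more electrophilic C-8 carbonyl because the C-5 carbonyl is a vinylogous ester of the ring oxygen, the silyl group ends on O-8 of the aromatised hydroquinone, and acid-catalysed lactonisation of the free C-5 hydroxyl onto the ester leaves that silyl ether in place as the protecting group.

Step 4
Reactants: 8 2-(bromomethyl)-1,3-difluoro-5-methoxybenzene; 9 2,2-dimethyloxirane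
Product: 13 5-fluoro-7-methoxy-2,2-dimethylchromane, via benzylic Grignard reagent 10 (not isolated), via bromomagnesium alkoxide 11 (not isolated), via potassium alkoxide 12 (not isolated)
Conditions: Mg, 2-MeTHF, 0 °C (slow addition of 8); then 9 (1.3 equiv.), CuI (5 mol%), −30 °C → rt; then KOtBu (1.5 equiv.), DMPU, 70 °C; one flask
Reagents that add atoms: none
Why: Magnesium insertion gives Grignard reagent 10, which under catalysis by monovalent copper opens the epoxide by SN2 attack at its CH2 carbon (the CH2–CH2 bond of ring E, C-4–C-3 of the chromane) to give alkoxide 11; cation exchange with KOtBu in DMPU gives the more nucleophilic potassium alkoxide 12, whose oxygen adds to an ortho C–F carbon and expels fluoride through a Meisenheimer anion (the ring E O–C-7 bond, O-1–C-8a of the chromane). The closest known reaction types are the CuI-catalysed opening of 1,1-disubstituted epoxides by benzylic Grignard reagents and the intramolecular SNAr etherification of fluoroarenes by tertiary alkoxides used to make 2,2-dimethylchromanes, run here in one flask as a formal [3+3] annulation. Ring E closes in the second event by a 6-exo-trig addition–elimination, helped by the gem-dimethyl (Thorpe–Ingold) effect and by inductive activation of the attacked carbon by the meta fluorine and the meta methoxy group. No stereocentre is formed. The step needs attack at the CH2 and not the quaternary carbon of the epoxide (secured by copper catalysis at low temperature, which should also outrun Lewis-acid rearrangement of the epoxide), coupling at the benzylic carbon and not at a ring carbon (both ortho positions carry fluorine), and a single site of etherification (the two fluorines are homotopic, so either closure gives 13, and the intramolecular displacement should outrun attack by tert-butoxide).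

Step 5
Reactants: 13 5-fluoro-7-methoxy-2,2-dimethylchromane
Product: 15 5-fluoro-7-methoxy-2,2-dimethylchromane-6-carboxylic acid, via aryllithium 14 (not isolated)
Conditions: lithium 2,2,6,6-tetramethylpiperidide (1.3 equiv.), THF, −78 °C; CO2; aq. HCl
Reagents that add atoms: carbon dioxide, O=C=O
Why: Deprotonation by the hindered lithium amide is acidity-controlled (directed ortho-metalation) and should take place at C-6, the only C–H flanked by fluorine and methoxy, and not at C-8 between the two ether oxygens, and the aryllithium is carboxylated at −78 °C before it can lose LiF to an aryne.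

Step 6
Reactants: 15 5-fluoro-7-methoxy-2,2-dimethylchromane-6-carboxylic acid
Product: 16 5-fluoro-7-methoxy-2,2-dimethylchromane-6-carbonyl chloride
Conditions: (COCl)2, DMF (cat.), CH2Cl2, 0 °C → rt; evaporate
Reagents that add atoms: oxalyl chloride, ClC(=O)C(Cl)=O
Why: Vilsmeier-type activation converts the hindered benzoic acid into its acid chloride under conditions that the aryl ethers and the aryl fluoride tolerate.

Step 7
Reactants: 16 5-fluoro-7-methoxy-2,2-dimethylchromane-6-carbonyl chloride; 7 silyl-protected pyrano-fused benzofuran-2(3H)-one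
Product: 18 3-(5-fluoro-7-methoxy-2,2-dimethylchromane-6-carbonyl) derivative of lactone 7 (drawn as the keto tautomer; C-3 racemic and enolised), via lithium enolate 17 (not isolated)
Conditions: 7, LiN(SiMe3)2 (2.2 equiv.), THF, −78 °C; then 16, −78 °C → rt; aq. NH4Cl
Reagents that add atoms: none
Why: The lactone is deprotonated at C-3 to the aromatic 2-oxidobenzofuran enolate and C-acylated by the acid chloride (Claisen-type acylation), the second equivalent of base trapping the more acidic β-keto lactone as its enolate so that any O-acyl isomer is funnelled to the C-acyl product.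

Step 8
Reactants: 18 β-keto lactone
Product: 20 5-O-methylformosanatin D, via silyl ether 19 (not isolated)
Conditions: Cs2CO3 (3 equiv.), DMF, 80 °C, argon; then H2O, rt
Reagents that add atoms: none
Why: The caesium enolate attacks through its lactone oxygen the only ortho C–F carbon of the aroyl ring (six-membered intramolecular SNAr activated by the ortho carbonyl, as in the chromone synthesis from 2-fluoroaryl 1,3-dicarbonyl compounds), which creates pyranone ring C and furan ring F at once, and the fluoride set free together with carbonate and water then cleaves the aryl silyl ether.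

Step 9
Reactants: 20 5-O-methylformosanatin D
Product: 21 Formosanatin D
Conditions: BCl3 (3 equiv.), CH2Cl2, −78 → −20 °C; aq. NaHCO3
Reagents that add atoms: none
Why: BCl3 chelates between the C-4 carbonyl and the peri C-5 methoxy oxygen and should cleave only this methyl ether at low temperature (chelation-controlled demethylation of 5-methoxychromones), leaving the tertiary alkyl aryl ethers of rings D and E and the chromene double bond untouched.

**Compound list**

1 | 2,5-dimethoxyphenol | COc1ccc(OC)c(O)c1 | starting material
2 | 3-methylbut-2-enal | CC(C)=CC=O | starting material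
3 | 5,8-dimethoxy-2,2-dimethyl-2H-chromene | COc1ccc(OC)c2OC(C)(C)C=Cc12 | intermediate
4 | 2,2-dimethyl-2H-chromene-5,8-dione | CC1(C)C=CC2=C(O1)C(=O)C=CC2=O | intermediate
5 | tert-butyl[(1-methoxyethenyl)oxy]dimethylsilane | COC(=C)O[Si](C)(C)C(C)(C)C | starting material
6 | methyl 2-[8-(tert-butyldimethylsilyloxy)-5-hydroxy-2,2-dimethyl-2H-chromen-6-yl]acetate (not isolated) | COC(=O)Cc1cc(O[Si](C)(C)C(C)(C)C)c2OC(C)(C)C=Cc2c1O | intermediate
7 | lactone of 2-[8-(tert-butyldimethylsilyloxy)-5-hydroxy-2,2-dimethyl-2H-chromen-6-yl]acetic acid (5-silyloxybenzofuran-2(3H)-one with a 2,2-dimethyl-2H-pyran fused at C-6/C-7, pyran O on C-6) | O=C1Cc2cc(O[Si](C)(C)C(C)(C)C)c3OC(C)(C)C=Cc3c2O1 | intermediate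
8 | 2-(bromomethyl)-1,3-difluoro-5-methoxybenzene (2,6-difluoro-4-methoxybenzyl bromide) | COc1cc(F)c(CBr)c(F)c1 | starting material
9 | 2,2-dimethyloxirane | CC1(C)CO1 | starting material
10 | (2,6-difluoro-4-methoxybenzyl)magnesium bromide (not isolated) | COc1cc(F)c(C[Mg]Br)c(F)c1 | intermediate
11 | bromomagnesium 4-(2,6-difluoro-4-methoxyphenyl)-2-methylbutan-2-olate (not isolated) | COc1cc(F)c(CCC(C)(C)O[Mg]Br)c(F)c1 | intermediate
12 | potassium 4-(2,6-difluoro-4-methoxyphenyl)-2-methylbutan-2-olate (not isolated) | COc1cc(F)c(CCC(C)(C)[O-])c(F)c1.[K+] | intermediate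
13 | 5-fluoro-7-methoxy-2,2-dimethylchromane | COc1cc(F)c2CCC(C)(C)Oc2c1 | intermediate
14 | (5-fluoro-7-methoxy-2,2-dimethylchroman-6-yl)lithium (not isolated) | COc1cc2OC(C)(C)CCc2c(F)c1[Li] | intermediate
15 | 5-fluoro-7-methoxy-2,2-dimethylchromane-6-carboxylic acid | COc1cc2OC(C)(C)CCc2c(F)c1C(=O)O | intermediate
16 | 5-fluoro-7-methoxy-2,2-dimethylchromane-6-carbonyl chloride | COc1cc2OC(C)(C)CCc2c(F)c1C(Cl)=O | intermediate
17 | lithium enolate of 7 (2-lithiooxybenzofuran form, not isolated) | [Li]Oc1cc2cc(O[Si](C)(C)C(C)(C)C)c3OC(C)(C)C=Cc3c2o1 | intermediate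
18 | 3-(5-fluoro-7-methoxy-2,2-dimethylchromane-6-carbonyl) derivative of lactone 7 (keto tautomer drawn; C-3 racemic, in equilibrium with the enol) | COc1cc2OC(C)(C)CCc2c(F)c1C(=O)C3C(=O)Oc4c3cc(O[Si](C)(C)C(C)(C)C)c5OC(C)(C)C=Cc45 | intermediate
19 | 5-O-methyl-5′-O-(tert-butyldimethylsilyl)formosanatin D (not isolated) | CC1(C)C=Cc2c(c(O[Si](C)(C)C(C)(C)C)cc3c2oc2oc4c5c(cc(OC)c4c(=O)c23)OC(C)(C)CC5)O1 | intermediate
20 | 5-O-methylformosanatin D | CC1(C)C=Cc2c(c(O)cc3c2oc2oc4c5c(cc(OC)c4c(=O)c23)OC(C)(C)CC5)O1 | intermediate
21 | Formosanatin D | CC1(C)C=Cc2c(c(O)cc3c2oc2oc4c5c(cc(O)c4c(=O)c23)OC(C)(C)CC5)O1 | target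

**Step count and risks**

Total steps: 9. Longest linear sequence: 6 steps (steps 4–9; the other branch, steps 1–3 and 7–9, is equally long).

Steps most likely to fail:

Step 4. What may go wrong: Wurtz homocoupling during magnesium insertion, Lewis-acid rearrangement of the epoxide before C–C coupling, or incomplete cation exchange so that the alkoxide does not cyclise. Fallback, which makes the two bonds in separate operations and brings in the ring oxygen by hydration: set out from 8 and couple it with 2-methylallylmagnesium chloride (Li2CuCl4 cat., THF, −20 °C) to give 1,3-difluoro-5-methoxy-2-(3-methylbut-3-en-1-yl)benzene F1. Mukaiyama hydration (Co(acac)2, PhSiH3, O2, i-PrOH) should then give 4-(2,6-difluoro-4-methoxyphenyl)-2-methylbutan-2-ol F2. KOtBu in DMPU at 70 °C converts F2 into potassium alkoxide 12, where the route is rejoined (12 → 13).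

Step 5. What may go wrong: poor site selectivity of the deprotonation (C-8 between the two oxygens competing with C-6), or loss of LiF from the aryllithium to an aryne. Fallback, which fixes the site by electrophilic substitution instead of deprotonation: set out from 13 and brominate para to the ring oxygen (N-bromosuccinimide, MeCN, 0 °C) to give 6-bromo-5-fluoro-7-methoxy-2,2-dimethylchromane F3. Bromine–lithium exchange (n-BuLi, THF, −78 °C) then gives aryllithium 14, where the route is rejoined (14 → 15 with CO2).

Step 9. What may go wrong: addition of HCl across the 2H-chromene ring D, or Lewis-acid cleavage of a tertiary alkyl aryl ether, during the demethylation. Fallback, which moves the demethylation to a stage without ring D and carries the ring A phenol as a self-activating acetonide: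
- Set out from 15; BCl3 (CH2Cl2, −78 → 0 °C) gives 5-fluoro-7-hydroxy-2,2-dimethylchromane-6-carboxylic acid F4.
- Acetone, (CF3CO)2O and CF3CO2H convert F4 into the 2,2-dimethyl-1,3-dioxin-4-one (salicylate acetonide) fused across C-6/C-7 of the chromane F5.
- Lithium enolate 17 (from 7 and LiN(SiMe3)2, THF, −78 °C → rt) is C-acylated by F5 with loss of acetone to give the 5-hydroxy analogue of keto lactone 18 F6.
- Cs2CO3 in DMF at 80 °C closes ring C to 5′-O-(tert-butyldimethylsilyl)formosanatin D F7 (not isolated); water then removes the silyl group as in step 8 and the route is rejoined at target 21.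

Further compounds
F1 | step 4 | 1,3-difluoro-5-methoxy-2-(3-methylbut-3-en-1-yl)benzene | COc1cc(F)c(CCC(C)=C)c(F)c1
F2 | step 4 | 4-(2,6-difluoro-4-methoxyphenyl)-2-methylbutan-2-ol | COc1cc(F)c(CCC(C)(C)O)c(F)c1
F3 | step 5 | 6-bromo-5-fluoro-7-methoxy-2,2-dimethylchromane | COc1cc2OC(C)(C)CCc2c(F)c1Br
F4 | step 9 | 5-fluoro-7-hydroxy-2,2-dimethylchromane-6-carboxylic acid | OC(=O)c1c(O)cc2OC(C)(C)CCc2c1F
F5 | step 9 | 2,2-dimethyl-1,3-dioxin-4-one (acetonide) of F4, fused across C-6/C-7 of the 5-fluoro-2,2-dimethylchromane | CC1(C)OC(=O)c2c(F)c3CCC(C)(C)Oc3cc2O1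
F6 | step 9 | 3-(5-fluoro-7-hydroxy-2,2-dimethylchromane-6-carbonyl) derivative of lactone 7 (keto tautomer drawn; C-3 racemic, enolised) | Oc1cc2OC(C)(C)CCc2c(F)c1C(=O)C3C(=O)Oc4c3cc(O[Si](C)(C)C(C)(C)C)c5OC(C)(C)C=Cc45
F7 | step 9 | 5′-O-(tert-butyldimethylsilyl)formosanatin D (not isolated) | CC1(C)C=Cc2c(c(O[Si](C)(C)C(C)(C)C)cc3c2oc2oc4c5c(cc(O)c4c(=O)c23)OC(C)(C)CC5)O1
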